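Remark on the chemistry (assumption): the target has no stereocentre; di-tert-butyl squarate 2 is taken as a purchasable squaric ester; the intermediates with one stereocentre (4, 5, 11) are racemic, and that centre is destroyed again within the same step.

Ring numbering used throughout (target 15): C1(=O), C2(OH), C3(hexadecyl), C4(=O), C5(OMe), C6(H).

## The problem

Target 15 is a p-benzoquinone, one six-membered ring with carbonyls at C1 and C4, that carries four different groups on the other four carbons: OH at C2, an unbranched C16 chain at C3, OMe at C5 and H at C6. There is no stereocentre, so the problem is purely constitutional: every group must reach the right carbon. The ring is almost symmetrical. The oxygens at C2 and C5 are a vinylogous acid and its methyl ester, and C3 and C6 are both α-carbons of β-oxygenated enones. A route that buys this ring ready-made must therefore later choose between two nearly equal oxygens or two nearly equal carbons. The chain must be joined at C3, the most crowded position, between C2–OH and C4=O. The finished hydroxyquinone exchanges its C5 methoxy group with nucleophiles, is hydrolysed by aqueous acid or base and is easily reduced, so the last steps must be mild and free of nucleophiles. The feature that opens another way is the carbon pattern itself. C1(=O)–C2(O)=C3(alkyl)–C4(=O) is a squarate-derived cyclobutenedione whose C1–C4 bond has been cut, and C5(OMe)=C6(H) is methoxyethyne. The single ring hydrogen at C6 is what a 4-alkynyl-4-hydroxycyclobutenone ring expansion leaves there, because it is the hydroxyl hydrogen of the carbinol carbon C1.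

## Retrosynthesis

**15 ⇒ 14.** The C2 hydroxyl is traced back to its tert-butyl ether (cut: O–C(CH3)3).
- For this cut: the C2 oxygen then carries tert-butyl (from the squarate) and the C5 oxygen carries methyl (from the alkyne) from the first step onward, so no selection between the two oxygens is ever needed.
- Against its neighbours: a free OH would quench the acetylide, and two methyl ethers would demand a selective hydrolysis at the end.
- Simplification: 14 is no simpler in skeleton, but it removes the OH/OMe choice from the plan.
- Forward demand: anhydrous acidolysis that leaves the C5 methyl ether alone.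

**14 ⇒ 6 + 9.** The ring bonds C1–C6 and C4–C5 are cut and the transannular bond C1–C4 is re-formed. This returns the six-membered ring to cyclobutenedione 6 (C1–C4, with chain and tert-butoxy group in place) and methoxyethyne 9 (C5, C6).
- For this cut: both building blocks carry their own oxygen, so the 2,5-oxygen pattern follows from the connectivity.
- Against its neighbours: the reverse assignment, chain on the alkyne and both oxygens on the four-membered ring, would put the oxygens on adjacent carbons. A diene/dienophile cut would need two oxygenated partners and an oxidation-level adjustment.
- Simplification: 6 is a four-membered ring with two kinds of substituent, and 9 has four heavy atoms.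
- Forward demand: the acetylide 10 must attack the carbonyl that becomes C1; carbinol 11 must open to ketene 12; 12 must close to the six-membered ring through diradical 13, not to a five-membered ring.

**6 ⇒ 2 + 3 (from 1).** The C3–chain bond is cut.
- For this cut: squarate 2 is symmetrical, so Grignard reagent 3 can add to either carbonyl with the same result. The one unsymmetrical decision of the synthesis, where the chain sits relative to the two oxygens, is made without any selectivity question.
- Against its neighbours: cutting the same bond at the quinone stage meets the C3/C6 problem.
- Forward demand: a single 1,2-addition to give alkoxide 4, then activation as trifluoroacetate 5 and loss of one tert-butyl group with carbonyl transposition.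

**9 ⇒ 7.** The two π bonds of the alkyne are traced back to a chloroacetal by formal addition of methanol and hydrogen chloride. Acetal 7 is a bulk chemical; the forward reaction is a double elimination that holds the product as the involatile acetylide 8 until the quench.

## Roads not taken

**Alternative 1:** (the obvious one) cut the C3–chain bond on a ready-made tetra-oxygenated benzene.
- Forward: lithiation of 1,2,4,5-tetramethoxybenzene between two methoxy groups and alkylation with 1 to give 3-hexadecyl-1,2,4,5-tetramethoxybenzene A1; oxidation with (NH4)2Ce(NO3)6 to 3-hexadecyl-2,5-dimethoxy-1,4-benzoquinone A2; hydrolysis of one methoxy group to 15.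
- Why not: the last step must tell the C2 from the C5 methoxy group of A2. Both are vinylogous methyl esters that differ only in their neighbour (chain or hydrogen), so the outcome rests on a small steric bias, and hydrolysis of both groups competes. The hindered aryllithium also meets a long primary bromide, where elimination competes. The step count is similar, but the decisive step is a selectivity gamble that the chosen plan does not contain.

**Alternative 2:** cut the same bond on the quinone by a three-component reductive alkylation.
- Forward: 2,5-dihydroxy-1,4-benzoquinone, hexadecanal and a Hantzsch ester under amine catalysis give 3-hexadecyl-2,5-dihydroxy-1,4-benzoquinone A3 in one step; mono-O-methylation gives 15.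
- Why not: the two hydroxyls of A3 exchange roles by tautomerism (C1/C4 carbonyl shift). The methylating agent meets one ambident vinylogous acid and nothing in A3 fixes which oxygen is alkylated; double methylation competes as well. Short, but regiochemically blind at the final bond.

**Alternative 3:** a like-polarity radical union at C3.
- Forward: decarboxylative alkylation of 2-hydroxy-5-methoxy-1,4-benzoquinone A4 with heptadecanoic acid (AgNO3, (NH4)2S2O8) to give 15 directly.
- Why not: the nucleophilic primary radical must choose C3 over C6 of A4, which are electronically alike. Product 15 keeps a free C6–H and can be alkylated again. A4 itself poses the mono-methylation problem of Alternative 2. The chosen plan assigns every ring position by construction.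

Key step: step 3

## Route

**Step 1**
Reactants: 1 1-bromohexadecane; 2 di-tert-butyl squarate (3,4-di-tert-butoxycyclobut-3-ene-1,2-dione)
Product: 6 3-tert-butoxy-4-hexadecylcyclobut-3-ene-1,2-dione, via hexadecylmagnesium bromide 3 (not isolated), via bromomagnesium alkoxide 4 (not isolated), via tertiary trifluoroacetate 5 (not isolated)
Conditions: 1, Mg, THF, 40 °C; then 2, THF, −78 → −40 °C; (CF3CO)2O, −78 → 0 °C; cold aq. NaHCO3
Reagents that add atoms: none
Why: Grignard 1,2-addition to one of the two equivalent carbonyls of the symmetrical squarate gives 4, whose remaining carbonyl is a deactivated vinylogous ester and resists a second addition. O-Trifluoroacetylation to 5 and ionisation give a tert-butoxy-stabilised cyclobutenyl cation that sheds its tert-butyl group as 2-methylpropene; this is the standard squarate-to-3-alkoxy-4-alkylcyclobutenedione transposition.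

**Step 2**
Reactants: 7 2-chloro-1,1-dimethoxyethane
Product: 9 methoxyethyne, via sodium methoxyacetylide 8 (not isolated)
Conditions: NaNH2 (3 equiv), liquid NH3, −33 °C; cold saturated aq. NaCl; distilled into a −78 °C trap and taken up in cold THF
Reagents that add atoms: none
Why: Classical double elimination of a haloacetal (loss of methanol, then of hydrogen chloride). The third equivalent of amide holds the product as involatile acetylide 8 until the cold aqueous quench, after which the low-boiling alkyne is distilled directly into the solvent of the next step.

**Step 3**
Reactants: 6 3-tert-butoxy-4-hexadecylcyclobut-3-ene-1,2-dione; 9 methoxyethyne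
Product: 14 2-tert-butoxy-3-hexadecyl-5-methoxy-1,4-benzoquinone, via lithium methoxyacetylide 10 (not isolated), via alkynyl carbinol 11 (not isolated), via enynylketene 12 (not isolated), via aryl-phenoxyl diradical 13 (not isolated)
Conditions: 9 (1.3 equiv), n-BuLi (1.2 equiv), THF, −78 °C; 6, THF, −78 °C; aq. NH4Cl, −78 → 0 °C; organic phase dried, solvent changed cold to degassed toluene; 100 °C
Reagents that add atoms: none
Why: Lithium acetylide 10 should add to the one carbonyl of 6 that is a true ketone (the carbon that becomes C1, next to the tert-butoxy-bearing C2), because the other carbonyl (future C4) is the deactivated end of the vinylogous ester O=C4–C3=C2–OtBu; this forms C1–C6 and fixes which carbonyl ends up beside the chain. On heating, carbinol 11 opens by thermal conrotatory 4π electrocyclic cleavage of the C1–C4 σ bond with the donor hydroxyl rotating outward (torquoselectivity), so enynylketene 12 forms with the alkyne held cis to the ketene. The ketene carbon C4 then bonds to the methoxy-bearing alkyne terminus C5 in a six-membered cycloaromatisation (Moore cyclisation, the ketene counterpart of the Myers–Saito closure, formally 6-endo at the alkyne) to give diradical 13, with a phenoxyl oxygen on C4 and a σ radical on C6. Transfer of the hydroxyl hydrogen from the C1 oxygen to C6 quenches both radical centres and gives quinone 14 with the lone ring hydrogen at C6. The closest known reaction type is the thermal ring expansion of 4-alkynyl-4-hydroxycyclobutenones to 1,4-benzoquinones (Moore rearrangement), established for 2-alkyl-3-alkoxycyclobutenones including tert-butoxy ones and for alkoxyethynyl groups. The selectivity needed is six-ring against five-ring closure (bonding of C4 to C6 would give an alkylidenecyclopentenedione); an oxygen substituent on the alkyne terminus does not stabilise the exocyclic vinyl radical of the five-ring path as aryl, silyl or ester groups do, so the six-ring path should prevail. The methyl ynol ether has no β-hydrogen and cannot fragment by retro-ene loss of an alkene at this temperature, and the only stereocentre involved (C1 of racemic 11) is destroyed, so no stereocontrol is required.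

**Step 4**
Reactants: 14 2-tert-butoxy-3-hexadecyl-5-methoxy-1,4-benzoquinone
Product: 15 3-hexadecyl-2-hydroxy-5-methoxy-1,4-benzoquinone
Conditions: CF3CO2H, CH2Cl2, 0 °C → rt; evaporation
Reagents that add atoms: none
Why: Acidolysis of a tert-butyl vinylogous ester: protonation at the conjugated C4 carbonyl and E1 loss of the tert-butyl cation as 2-methylpropene. The C5 methyl ether cannot ionise this way, and without water or another nucleophile it is not exchanged; should part of the tert-butyl group already be lost thermally in step 3, that material is 15 and passes through unchanged.

## Compound list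

1 | 1-bromohexadecane | CCCCCCCCCCCCCCCCBr | starting material
2 | di-tert-butyl squarate (3,4-di-tert-butoxycyclobut-3-ene-1,2-dione) | CC(C)(C)OC1=C(OC(C)(C)C)C(=O)C1=O | starting material
3 | hexadecylmagnesium bromide | CCCCCCCCCCCCCCCC[Mg]Br | intermediate
4 | bromomagnesium 2,3-di-tert-butoxy-1-hexadecyl-4-oxocyclobut-2-en-1-olate (racemic) | CCCCCCCCCCCCCCCCC1(O[Mg]Br)C(OC(C)(C)C)=C(OC(C)(C)C)C1=O | intermediate
5 | 2,3-di-tert-butoxy-1-hexadecyl-4-oxocyclobut-2-en-1-yl trifluoroacetate (racemic) | CCCCCCCCCCCCCCCCC1(OC(=O)C(F)(F)F)C(OC(C)(C)C)=C(OC(C)(C)C)C1=O | intermediate
6 | 3-tert-butoxy-4-hexadecylcyclobut-3-ene-1,2-dione | CCCCCCCCCCCCCCCCC1=C(OC(C)(C)C)C(=O)C1=O | intermediate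
7 | 2-chloro-1,1-dimethoxyethane | COC(CCl)OC | starting material
8 | sodium methoxyacetylide | [Na+].[C-]#COC | intermediate
9 | methoxyethyne | COC#C | intermediate
10 | lithium methoxyacetylide | [Li]C#COC | intermediate
11 | 3-tert-butoxy-2-hexadecyl-4-hydroxy-4-(methoxyethynyl)cyclobut-2-en-1-one (racemic) | CCCCCCCCCCCCCCCCC1=C(OC(C)(C)C)C(O)(C#COC)C1=O | intermediate
12 | (3Z)-3-tert-butoxy-2-hexadecyl-4-hydroxy-6-methoxyhexa-1,3-dien-5-yn-1-one (enynylketene, alkyne cis to the ketene carbon) | CCCCCCCCCCCCCCCCC(=C=O)/C(OC(C)(C)C)=C(/O)C#COC | intermediate
13 | 3-tert-butoxy-2-hexadecyl-4-hydroxy-6-methoxyphenoxyl with a second radical centre at ring carbon 5 (σ,π-diradical) | CCCCCCCCCCCCCCCCc1c(OC(C)(C)C)c(O)[c]c(OC)c1[O] | intermediate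
14 | 2-tert-butoxy-3-hexadecyl-5-methoxy-1,4-benzoquinone | CCCCCCCCCCCCCCCCC1=C(OC(C)(C)C)C(=O)C=C(OC)C1=O | intermediate
15 | 3-hexadecyl-2-hydroxy-5-methoxy-1,4-benzoquinone (CNP0125193.0) | CCCCCCCCCCCCCCCCC1=C(O)C(=O)C=C(OC)C1=O | target

## Step count and risks

Total step count: 4. Longest linear sequence: 3 steps (1 → 3 → 4); step 2 supplies the two-carbon partner.

**Step 3 (key step).**
- What may go wrong: diversion of enynylketene 12 from the six-ring closure. It may close to a five-membered ring, or be captured intermolecularly by a hydroxyl group. The tert-butyl group may also be lost before ring opening. Because 11 is carried on crude, material from attack at the wrong carbonyl enters the thermolysis as well.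
- Fallback: it sets out from 11, kept cold in solution, and comes back at 14. Semi-hydrogenation of the ynol ether (H2, Pd on CaCO3 poisoned with Pb(OAc)2, quinoline, EtOAc, 0 °C) should give (Z)-3-tert-butoxy-2-hexadecyl-4-hydroxy-4-(2-methoxyethenyl)cyclobut-2-en-1-one F1. Heating F1 in toluene (80–100 °C) should open the ring and close the six-membered ring by a concerted 6π electrocyclisation, which involves no diradical and offers no five-ring option. Enolisation then gives 2-tert-butoxy-3-hexadecyl-5-methoxybenzene-1,4-diol F2, which Ag2O in Et2O should oxidise to 14.

**Step 2.**
- What may go wrong: loss of 9 by evaporation (it boils near room temperature) and base- or heat-induced oligomerisation during distillation, so that too little titrated alkyne reaches step 3.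
- Fallback: it avoids the free alkyne altogether. It does not set out from a compound of the route: trichloroethene and methanol take the place of 7, and it comes back at 10. Methanol, KH and trichloroethene in THF should give the distillable (E)-1,2-dichloro-1-methoxyethene F3 by dehydrochlorination and alkoxide addition. F3 with n-BuLi (2 equiv, THF, −78 °C) should lose chloride and then undergo chlorine–lithium exchange to give 10 directly, free of amines and alkoxides, ready for 6.

**Step 1.**
- What may go wrong: erosion of the mono-adduct by β-hydride reduction of the squarate carbonyl or a second addition of the sp3 Grignard reagent, and partial loss of the second tert-butyl group to the acid released on trifluoroacetylation.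
- Fallback: it sets out from 2 and comes back at 6; the chain comes from 1-hexadecyne in place of 1. Lithium hexadec-1-ynide (1-hexadecyne, n-BuLi, THF, −78 °C) should add cleanly to 2 to give 2,3-di-tert-butoxy-4-(hexadec-1-yn-1-yl)-4-hydroxycyclobut-2-en-1-one F4. Hydrogenation of the alkyne at room temperature (H2, PtO2, EtOAc) should give 2,3-di-tert-butoxy-4-hexadecyl-4-hydroxycyclobut-2-en-1-one F5. Treatment of F5 with (CF3CO)2O at −78 → 0 °C, as in step 1, should give 6.

## Further compounds

F1 | step 3 | (Z)-3-tert-butoxy-2-hexadecyl-4-hydroxy-4-(2-methoxyethenyl)cyclobut-2-en-1-one (racemic) | CCCCCCCCCCCCCCCCC1=C(OC(C)(C)C)C(O)(/C=C\OC)C1=O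
F2 | step 3 | 2-tert-butoxy-3-hexadecyl-5-methoxybenzene-1,4-diol | CCCCCCCCCCCCCCCCc1c(OC(C)(C)C)c(O)cc(OC)c1O
F3 | step 2 | (E)-1,2-dichloro-1-methoxyethene | CO/C(Cl)=C\Cl
F4 | step 1 | 2,3-di-tert-butoxy-4-(hexadec-1-yn-1-yl)-4-hydroxycyclobut-2-en-1-one (racemic) | CCCCCCCCCCCCCCC#CC1(O)C(OC(C)(C)C)=C(OC(C)(C)C)C1=O
F5 | step 1 | 2,3-di-tert-butoxy-4-hexadecyl-4-hydroxycyclobut-2-en-1-one (racemic) | CCCCCCCCCCCCCCCCC1(O)C(OC(C)(C)C)=C(OC(C)(C)C)C1=O
A1 | alternative 1 | 3-hexadecyl-1,2,4,5-tetramethoxybenzene | CCCCCCCCCCCCCCCCc1c(OC)c(OC)cc(OC)c1OC
A2 | alternative 1 | 3-hexadecyl-2,5-dimethoxy-1,4-benzoquinone | CCCCCCCCCCCCCCCCC1=C(OC)C(=O)C=C(OC)C1=O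
A3 | alternative 2 | 3-hexadecyl-2,5-dihydroxy-1,4-benzoquinone | CCCCCCCCCCCCCCCCC1=C(O)C(=O)C=C(O)C1=O
A4 | alternative 3 | 2-hydroxy-5-methoxy-1,4-benzoquinone | COC1=CC(=O)C(O)=CC1=O
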